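**Strategy.** The nine-membered oxacycle (O–C3–C4=C5–C6–C7–C8–C9–C10) is made one atom too large: a ten-membered thiacycle with sulfur between C4 and C5 is closed first and then contracted by loss of SO2. The precursor is the macrocyclic E-vinyl sulfone 22 (C5=C6), whose C4–H lies between the sulfone and the 3(2H)-furanone. One operation with LiOOt-Bu epoxidises C5=C6, lets the C4 carbanion open the epoxide at C5 (epoxy-Ramberg–Bäcklund), expels SO2 and lets the freed C6 alkoxide close the γ-lactone. The step exploits the allylic array C4=C5–C6–O of the oxonine. C10 is set by asymmetric allylation, C7/C8 by an Evans aldol, C6 by the macrocycle.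

Key step: step 15

Remark (assumption): germacrane numbering is used throughout. C1 is the furanone C=O, C2 the furanone CH, C3–O–C10 the ether bridge, C14 the CH3 on C10, C15 the CH2O on C4, C6 the lactone carbinol, C8 the angelate carbinol, and C11/C12/C13 the lactone α-carbon, carbonyl and exocyclic CH2. Compounds 10–23 are carried as C4-epimer mixtures, because C4 becomes sp2 in step 15.

**Step 1**
Reactants: 1 2,5-dimethylfuran-3(2H)-one; 2 allyl chloroformate
Product: 3 allyl 2,5-dimethylfuran-3-yl carbonate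
Conditions: NaHMDS, THF, −78 °C; then 2, −78 → 0 °C
Reagents that add atoms: none
Why: The sodium enolate (a 3-oxidofuran) is O-acylated by the hard chloroformate, giving the allyl enol carbonate needed for decarboxylative allylation.

**Step 2**
Reactants: 3 allyl 2,5-dimethylfuran-3-yl carbonate
Product: 4 (R)-2-allyl-2,5-dimethylfuran-3(2H)-one
Conditions: Pd2(dba)3 (2.5 mol %), (R)-t-Bu-PHOX (6 mol %), THF, 25 °C
Reagents that add atoms: none
Why: In this Pd-catalysed decarboxylative asymmetric allylic alkylation (Tsuji allylation) the π-allyl-Pd/furanolate pair recombines at C2 inside the chiral PHOX pocket, which sets the quaternary C10 as R; the ligand antipode is assigned by analogy with cyclic ketone enol carbonates and is exchanged if the opposite sense is found.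

**Step 3**
Reactants: 4 (R)-2-allyl-2,5-dimethylfuran-3(2H)-one
Product: 5 (R)-2-allyl-5-(2-hydroxyethyl)-2-methylfuran-3(2H)-one
Conditions: LDA, THF, −78 °C; CH2O (gas, from cracked paraformaldehyde), −78 °C; aq NH4Cl
Reagents that add atoms: formaldehyde, C=O
Why: With C2 quaternary, LDA removes a proton from the 5-methyl group, and the extended dienolate adds to formaldehyde at its exocyclic γ-carbon (vinylogous aldol), which installs C15 on C4.

**Step 4**
Reactants: 5 (R)-2-allyl-5-(2-hydroxyethyl)-2-methylfuran-3(2H)-one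
Product: 6 (R)-2-allyl-5-[2-(tert-butyldimethylsilyloxy)ethyl]-2-methylfuran-3(2H)-one
Conditions: TBSCl, imidazole, DMF, 0 °C → rt
Reagents that add atoms: tert-butyldimethylsilyl chloride, CC(C)(C)[Si](C)(C)Cl
Why: Standard silylation of the primary alcohol protects C15–OH for the carbanion chemistry that follows.

**Step 5**
Reactants: 7 potassium 4-methylbenzenesulfonothioate; 8 diethyl (iodomethyl)phosphonate
Product: 9 S-[(diethoxyphosphoryl)methyl] 4-methylbenzenesulfonothioate
Conditions: DMF, 60 °C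
Reagents that add atoms: none
Why: SN2 S-alkylation of the thiosulfonate anion gives an electrophilic sulfur reagent that already carries the C5 phosphonate.

**Step 6**
Reactants: 6 (R)-2-allyl-5-[2-(tert-butyldimethylsilyloxy)ethyl]-2-methylfuran-3(2H)-one; 9 S-[(diethoxyphosphoryl)methyl] 4-methylbenzenesulfonothioate
Product: 10 C4-sulfide (C4 epimers; 10R)
Conditions: LDA (1.05 equiv), THF, −78 °C; cannulated into 9 (1.2 equiv), THF, −78 °C; aq NH4Cl
Reagents that add atoms: none
Why: γ-Sulfenylation of the lithium dienolate by the thiosulfonate (sulfinate leaving group) forms the C4–S bond; inverse addition limits proton transfer to the more acidic product, and −78 °C keeps the β-silyloxy dienolate from eliminating.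

**Step 7**
Reactants: 10 C4-sulfide
Product: 11 C4-sulfone (sulfonylmethylphosphonate)
Conditions: (NH4)6Mo7O24·4H2O (10 mol %), 30 % H2O2, EtOH, 0 °C → rt
Reagents that add atoms: hydrogen peroxide, OO
Why: Molybdate-catalysed peroxide oxidation takes sulfide to sulfone much faster than it attacks the terminal alkene or the push–pull enone.

**Step 8**
Reactants: 11 C4-sulfone
Product: 12 C8 aldehyde (2-oxoethyl on C10)
Conditions: OsO4 (2 mol %), NaIO4, 2,6-lutidine, dioxane/H2O 3:1, rt
Reagents that add atoms: osmium tetroxide (catalytic, reoxidised by NaIO4), O=[Os](=O)(=O)=O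
Why: Lemieux–Johnson cleavage attacks the unhindered terminal alkene in preference to the deactivated, trisubstituted furanone C=C and unveils the C8 aldehyde under buffered conditions.

**Step 9**
Reactants: 13 4-tert-butoxy-4-oxobutanoic acid; 14 (R)-4-benzyloxazolidin-2-one
Product: 16 tert-butyl 4-[(R)-4-benzyl-2-oxooxazolidin-3-yl]-4-oxobutanoate, via pivalic mixed anhydride 15 (not isolated)
Conditions: PivCl, Et3N, THF, −20 °C; then 14, LiCl, −20 °C → rt
Reagents that add atoms: none
Why: N-acylation of the oxazolidinone through the pivalic mixed anhydride (LiCl/Et3N protocol) occurs at the less hindered succinyl carbonyl.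

**Step 10**
Reactants: 16 tert-butyl 4-[(R)-4-benzyl-2-oxooxazolidin-3-yl]-4-oxobutanoate; 12 C8 aldehyde
Product: 18 syn-aldol adduct (7R,8S,10R), via Z-boron enolate 17 (not isolated)
Conditions: 16 (1.5 equiv), Bu2BOTf, i-Pr2NEt, CH2Cl2, −78 → 0 °C; 12, −78 → −20 °C; pH 7 buffer, MeOH, H2O2, 0 °C
Reagents that add atoms: none
Why: In this Evans syn-aldol the Z-boron enolate reacts through a Zimmerman–Traxler chair on the face away from the benzyl group, so the auxiliary sets C7 (R) and C8 (S) as the 7,8-syn pair; the tert-butyl ester keeps the γ-hydroxy ester from lactonising.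

**Step 11**
Reactants: 18 syn-aldol adduct
Product: 19 8-O-TBS ether
Conditions: TBSOTf, 2,6-lutidine, CH2Cl2, −78 °C
Reagents that add atoms: tert-butyldimethylsilyl triflate, CC(C)(C)[Si](C)(C)OS(=O)(=O)C(F)(F)F
Why: Silylation of the hindered secondary alcohol blocks retro-aldol and lactonisation and protects C8–OH until the end.

**Step 12**
Reactants: 19 8-O-TBS ether
Product: 20 S-ethyl thioester (C6)
Conditions: EtSH, n-BuLi, THF, −20 → 0 °C; aq NH4Cl
Reagents that add atoms: ethanethiol, CCS
Why: Lithium ethanethiolate transacylates the imide at the exocyclic carbonyl, leaving the tert-butyl ester and the phosphonate untouched and releasing the auxiliary.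

**Step 13**
Reactants: 20 S-ethyl thioester
Product: 21 C6 aldehyde
Conditions: Et3SiH, 10 % Pd/C, acetone, rt
Reagents that add atoms: none
Why: The Fukuyama reduction of a thioester stops at the aldehyde and spares ester, sulfone, phosphonate and enone.

**Step 14**
Reactants: 21 C6 aldehyde
Product: 22 ten-membered E-vinyl sulfone (5E,7S,8S,10R)
Conditions: LiCl, i-Pr2NEt, MeCN, 1 mM (syringe pump), rt → 40 °C
Reagents that add atoms: none
Why: Intramolecular Horner–Wadsworth–Emmons olefination under Masamune–Roush conditions closes the thiacycle as the E-vinyl sulfone; the amine base is chosen to spare the C7 stereocentre and to avoid the vinyl-to-allyl sulfone shift.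

**Step 15**
Reactants: 22 ten-membered E-vinyl sulfone
Product: 26 6,12-lactone with the nine-membered oxacycle (4Z,6R,7S,8S,10R), via epoxy sulfone 23 (not isolated), via episulfone alkoxide 24 (not isolated), via dienyl alkoxide 25 (not isolated)
Conditions: t-BuOOH (2.0 equiv, anhydrous), n-BuLi (1.8 equiv), THF, −78 °C; 22, −20 °C → rt; aq NH4Cl
Reagents that add atoms: tert-butyl hydroperoxide, CC(C)(C)OO
Why: Lithium tert-butyl peroxide adds to C6 of the vinyl sulfone and the α-sulfonyl carbanion closes the trans-epoxide 23 (nucleophilic epoxidation, 3-exo-tet at oxygen). The tert-butoxide released removes the C4–H (activated by sulfone and vinylogous ketone), and the C4 carbanion opens the epoxide at C5 with inversion (3-exo-tet) to episulfone 24, which loses SO2 stereospecifically to give the C4=C5 olefin and alkoxide 25. This is the epoxy-Ramberg–Bäcklund reaction in its ring-contracting mode (10 → 9), and the alkoxide then closes the γ-lactone on the tert-butyl ester (5-exo-trig). C6 is set in the epoxidation, where the peroxide should attack the outer face of the ring olefin, anti to ring carbon C8 with C7–H eclipsing the C=C, and its C–O bond is not broken afterwards. The Z geometry follows from the cis-fused episulfone, the only fusion the bicyclic frame allows. The step needs the correct epoxidation face (the main uncertainty) and C4–H rather than C7–H deprotonation, the latter secured by the far higher acidity of C4–H.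

**Step 16**
Reactants: 26 6,12-lactone
Product: 29 α-methylene lactone bis-TBS ether, via Mannich base 27 (not isolated), via ammonium iodide 28 (not isolated)
Conditions: LiHMDS (1.05 equiv), THF, −78 °C; CH2=NMe2+ I−, −78 → 0 °C; then MeI, CH2Cl2/MeOH, rt; then sat. aq NaHCO3/CH2Cl2, rt
Reagents that add atoms: Eschenmoser's salt, C=[N+](C)C.[I-]
Why: Kinetic deprotonation at C11, a Mannich reaction of the lactone enolate, quaternisation and E1cB loss of trimethylamine give the exocyclic methylene; the low temperature should favour the lactone α-proton over the remote C6–H.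

**Step 17**
Reactants: 29 α-methylene lactone bis-TBS ether
Product: 30 8,15-diol (6R,7R,8S,10R)
Conditions: HF·pyridine, THF/pyridine, 0 °C → rt
Reagents that add atoms: none
Why: Buffered fluoride cleaves both silyl ethers without touching the Michael acceptor, the lactone or the dienone.

**Step 18**
Reactants: 30 8,15-diol
Product: 31 15-acetate with free 8-OH
Conditions: Ac2O (1.1 equiv), 2,4,6-collidine, CH2Cl2, −20 → 0 °C
Reagents that add atoms: acetic anhydride, CC(=O)OC(C)=O
Why: The primary allylic C15–OH is acylated far faster than the hindered secondary C8–OH, and the weak base avoids lactone migration to O8.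

**Step 19**
Reactants: 31 15-acetate with free 8-OH; 32 angelic acid
Product: 34 target CNP0122132.1, via angelic trichlorobenzoic anhydride 33 (not isolated)
Conditions: 32, 2,4,6-trichlorobenzoyl chloride, Et3N, toluene, rt; then 31, toluene, 80 °C
Reagents that add atoms: none
Why: Yamaguchi-type esterification through the preformed mixed anhydride, run without DMAP, acylates C8–OH while keeping the Z geometry of the angelate (no isomerisation to tiglate).

**Compound list**

1 | 2,5-dimethylfuran-3(2H)-one (racemic) | CC1=CC(=O)C(C)O1 | starting material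
2 | allyl chloroformate | C=CCOC(Cl)=O | starting material
3 | allyl 2,5-dimethylfuran-3-yl carbonate | Cc1cc(OC(=O)OCC=C)c(C)o1 | intermediate
4 | (R)-2-allyl-2,5-dimethylfuran-3(2H)-one | CC1=CC(=O)[C@@](C)(CC=C)O1 | intermediate
5 | (R)-2-allyl-5-(2-hydroxyethyl)-2-methylfuran-3(2H)-one | OCCC1=CC(=O)[C@@](C)(CC=C)O1 | intermediate
6 | (R)-2-allyl-5-[2-(tert-butyldimethylsilyloxy)ethyl]-2-methylfuran-3(2H)-one | CC(C)(C)[Si](C)(C)OCCC1=CC(=O)[C@@](C)(CC=C)O1 | intermediate
7 | potassium 4-methylbenzenesulfonothioate | Cc1ccc(cc1)S(=O)(=O)[S-].[K+] | starting material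
8 | diethyl (iodomethyl)phosphonate | CCOP(=O)(CI)OCC | starting material
9 | S-[(diethoxyphosphoryl)methyl] 4-methylbenzenesulfonothioate | CCOP(=O)(CSS(=O)(=O)c1ccc(C)cc1)OCC | intermediate
10 | diethyl ({1-[(5R)-5-allyl-5-methyl-4-oxo-4,5-dihydrofuran-2-yl]-2-(TBS-oxy)ethyl}sulfanylmethyl)phosphonate (C4 epimers) | CCOP(=O)(CSC(CO[Si](C)(C)C(C)(C)C)C1=CC(=O)[C@@](C)(CC=C)O1)OCC | intermediate
11 | the corresponding sulfone (C4 epimers) | CCOP(=O)(CS(=O)(=O)C(CO[Si](C)(C)C(C)(C)C)C1=CC(=O)[C@@](C)(CC=C)O1)OCC | intermediate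
12 | sulfone aldehyde, C10 carries CH2CHO (10R; C4 epimers) | CCOP(=O)(CS(=O)(=O)C(CO[Si](C)(C)C(C)(C)C)C1=CC(=O)[C@@](C)(CC=O)O1)OCC | intermediate
13 | 4-tert-butoxy-4-oxobutanoic acid | CC(C)(C)OC(=O)CCC(=O)O | starting material
14 | (R)-4-benzyloxazolidin-2-one | O=C1N[C@H](Cc2ccccc2)CO1 | starting material
15 | 4-tert-butoxy-4-oxobutanoic pivalic anhydride | CC(C)(C)OC(=O)CCC(=O)OC(=O)C(C)(C)C | intermediate (not isolated)
16 | tert-butyl 4-[(R)-4-benzyl-2-oxooxazolidin-3-yl]-4-oxobutanoate | CC(C)(C)OC(=O)CCC(=O)N1C(=O)OC[C@H]1Cc1ccccc1 | intermediate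
17 | Z-dibutylboron enolate of 16 | CCCCB(CCCC)O/C(=C\CC(=O)OC(C)(C)C)N1C(=O)OC[C@H]1Cc1ccccc1 | intermediate (not isolated)
18 | Evans syn-aldol adduct: C6 imide, C7 bearing CH2CO2t-Bu, C8–OH (7R,8S,10R; C4 epimers) | CCOP(=O)(CS(=O)(=O)C(CO[Si](C)(C)C(C)(C)C)C1=CC(=O)[C@@](C)(C[C@H](O)[C@@H](CC(=O)OC(C)(C)C)C(=O)N2C(=O)OC[C@H]2Cc2ccccc2)O1)OCC | intermediate
19 | 8-O-TBS ether of 18 (7R,8S,10R) | CCOP(=O)(CS(=O)(=O)C(CO[Si](C)(C)C(C)(C)C)C1=CC(=O)[C@@](C)(C[C@H](O[Si](C)(C)C(C)(C)C)[C@@H](CC(=O)OC(C)(C)C)C(=O)N2C(=O)OC[C@H]2Cc2ccccc2)O1)OCC | intermediate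
20 | C6 S-ethyl thioester (7R,8S,10R) | CCOP(=O)(CS(=O)(=O)C(CO[Si](C)(C)C(C)(C)C)C1=CC(=O)[C@@](C)(C[C@H](O[Si](C)(C)C(C)(C)C)[C@@H](CC(=O)OC(C)(C)C)C(=O)SCC)O1)OCC | intermediate
21 | C6 aldehyde (7R,8S,10R) | CCOP(=O)(CS(=O)(=O)C(CO[Si](C)(C)C(C)(C)C)C1=CC(=O)[C@@](C)(C[C@H](O[Si](C)(C)C(C)(C)C)[C@@H](CC(=O)OC(C)(C)C)C=O)O1)OCC | intermediate
22 | ten-membered cyclic E-vinyl sulfone (ring O–C3–C4–S–C5=C6–C7–C8–C9–C10; 5E,7S,8S,10R; C4 epimers) | CC(C)(C)[Si](C)(C)OCC1C2=CC(=O)[C@@](C)(C[C@H](O[Si](C)(C)C(C)(C)C)[C@@H](CC(=O)OC(C)(C)C)/C=C/S1(=O)=O)O2 | intermediate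
23 | 5,6-trans-epoxy sulfone of 22 (5S,6S,7S,8S,10R) | CC(C)(C)[Si](C)(C)OCC1C2=CC(=O)[C@@](C)(C[C@H](O[Si](C)(C)C(C)(C)C)[C@@H](CC(=O)OC(C)(C)C)[C@@H]3O[C@H]3S1(=O)=O)O2 | intermediate (not isolated)
24 | cis-fused C4/C5 episulfone, lithium C6-alkoxide | CC(C)(C)[Si](C)(C)OC[C@]12C3=CC(=O)[C@@](C)(C[C@H](O[Si](C)(C)C(C)(C)C)[C@@H](CC(=O)OC(C)(C)C)[C@H]([O-])[C@H]1S2(=O)=O)O3.[Li+] | intermediate (not isolated)
25 | lithium C6-alkoxide of the nine-membered 4Z-diene tert-butyl ester (6R,7S,8S,10R) | CC(C)(C)OC(=O)C[C@H]1[C@H]([O-])/C=C(/CO[Si](C)(C)C(C)(C)C)C2=CC(=O)[C@@](C)(C[C@@H]1O[Si](C)(C)C(C)(C)C)O2.[Li+] | intermediate (not isolated)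
26 | 8,15-bis-O-TBS 11,13-dihydro lactone (4Z,6R,7S,8S,10R) | C1C(=O)O[C@@H]2/C=C(/CO[Si](C)(C)C(C)(C)C)C3=CC(=O)[C@@](C)(C[C@H](O[Si](C)(C)C(C)(C)C)[C@@H]12)O3 | intermediate
27 | 11-(dimethylaminomethyl) lactone (C11 epimers) | CN(C)CC1C(=O)O[C@@H]2/C=C(/CO[Si](C)(C)C(C)(C)C)C3=CC(=O)[C@@](C)(C[C@H](O[Si](C)(C)C(C)(C)C)[C@@H]12)O3 | intermediate (not isolated)
28 | 11-(trimethylammoniomethyl) lactone iodide | C[N+](C)(C)CC1C(=O)O[C@@H]2/C=C(/CO[Si](C)(C)C(C)(C)C)C3=CC(=O)[C@@](C)(C[C@H](O[Si](C)(C)C(C)(C)C)[C@@H]12)O3.[I-] | intermediate (not isolated)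
29 | 8,15-bis-O-TBS α-methylene lactone (4Z,6R,7S,8S,10R) | C=C1C(=O)O[C@@H]2/C=C(/CO[Si](C)(C)C(C)(C)C)C3=CC(=O)[C@@](C)(C[C@H](O[Si](C)(C)C(C)(C)C)[C@@H]12)O3 | intermediate
30 | 8,15-diol (4Z,6R,7R,8S,10R) | C=C1C(=O)O[C@@H]2/C=C(/CO)C3=CC(=O)[C@@](C)(C[C@H](O)[C@@H]12)O3 | intermediate
31 | 15-O-acetyl-8-ol (4Z,6R,7R,8S,10R) | C=C1C(=O)O[C@@H]2/C=C(/COC(C)=O)C3=CC(=O)[C@@](C)(C[C@H](O)[C@@H]12)O3 | intermediate
32 | angelic acid, (Z)-2-methylbut-2-enoic acid | C/C=C(/C)C(=O)O | starting material
33 | angelic 2,4,6-trichlorobenzoic anhydride | C/C=C(/C)C(=O)OC(=O)c1c(Cl)cc(Cl)cc1Cl | intermediate (not isolated)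
34 | CNP0122132.1: 15-acetoxy-8-angeloyloxy furanoheliangolide (4Z,6R,7R,8S,10R) | C=C1C(=O)O[C@@H]2/C=C(/COC(C)=O)C3=CC(=O)[C@@](C)(C[C@H](OC(=O)/C(C)=C\C)[C@@H]12)O3 | target

**Step count.** Total: 19 steps. Longest linear sequence: 17 steps (1–4, 6–8, 10–19).

**Steps most likely to fail**

Step 15 (key step). The peroxide may be delivered to the inner face of the C5=C6 olefin, which would give the wrong C6 configuration; base-induced vinyl-to-allyl sulfone migration or loss of silyloxide from the C4 carbanion may also compete. Fallback: C6 is set by reagent control instead of by the macrocycle. It sets out from 22: the cascade is run as in step 15 but quenched at −20 °C before lactonisation, which would give the 6-epimeric hydroxy tert-butyl ester F1. Dess–Martin oxidation gives the C6 enone F2, and the appropriate Me-CBS enantiomer with BH3·SMe2 (alkenyl branch as the large group) reduces it to the (6R)-hydroxy ester F3. Brief treatment with t-BuOLi in THF closes the lactone, and the fallback comes back to the route at 26.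

Step 14. The ring closure may be slower than oligomerisation because of the strain of an E-olefin in the ten-membered ring, and the aldehyde may epimerise at C7 on long exposure to base. Fallback: the ring is closed by metathesis. It sets out from 21: Takai–Lombardo methylenation (Zn, CH2Br2, TiCl4) gives the terminal alkene phosphonate F4. An intermolecular Horner–Wadsworth–Emmons reaction with aqueous formaldehyde (K2CO3) turns the sulfonylmethylphosphonate into the vinyl sulfone diene F5. Ring-closing metathesis (Hoveyda–Grubbs II, toluene, 80 °C, high dilution) then joins C5 and C6 with loss of ethylene, and the fallback comes back at 22.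

Step 2. The flat furanolate may give poor facial discrimination in the chiral pocket, which would mean low enantiomeric purity at C10. Fallback: resolution in place of catalysis. It sets out from 1: direct C2-allylation (LDA, allyl bromide, THF, −78 °C) gives racemic 2-allyl-2,5-dimethylfuran-3(2H)-one F6, which is resolved by preparative chiral SFC; the R enantiomer is 4, where the fallback comes back to the route.

**Further compounds**

F1 | step 15 | (6S)-hydroxy tert-butyl ester, the 6-epimer of neutral 25 | CC(C)(C)OC(=O)C[C@H]1[C@@H](O)/C=C(/CO[Si](C)(C)C(C)(C)C)C2=CC(=O)[C@@](C)(C[C@@H]1O[Si](C)(C)C(C)(C)C)O2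
F2 | step 15 | C6 ketone (4Z-enone) tert-butyl ester | CC(C)(C)OC(=O)C[C@H]1C(=O)/C=C(/CO[Si](C)(C)C(C)(C)C)C2=CC(=O)[C@@](C)(C[C@@H]1O[Si](C)(C)C(C)(C)C)O2
F3 | step 15 | (6R)-hydroxy tert-butyl ester, neutral form of 25 | CC(C)(C)OC(=O)C[C@H]1[C@H](O)/C=C(/CO[Si](C)(C)C(C)(C)C)C2=CC(=O)[C@@](C)(C[C@@H]1O[Si](C)(C)C(C)(C)C)O2
F4 | step 14 | C7-vinyl sulfonylmethylphosphonate (methylenated 21) | CCOP(=O)(CS(=O)(=O)C(CO[Si](C)(C)C(C)(C)C)C1=CC(=O)[C@@](C)(C[C@H](O[Si](C)(C)C(C)(C)C)[C@@H](CC(=O)OC(C)(C)C)C=C)O1)OCC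
F5 | step 14 | vinyl sulfone diene for ring-closing metathesis | C=CS(=O)(=O)C(CO[Si](C)(C)C(C)(C)C)C1=CC(=O)[C@@](C)(C[C@H](O[Si](C)(C)C(C)(C)C)[C@@H](CC(=O)OC(C)(C)C)C=C)O1
F6 | step 2 | racemic 2-allyl-2,5-dimethylfuran-3(2H)-one | CC1=CC(=O)C(C)(CC=C)O1
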